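## Retrosynthetic overview

1. The target is disconnected to its tri-O-benzyl ether, unmasked last by hydrogenolysis.
2. Ring A is the only ring formed. Its C2–C3 and C1–C6 bonds ([2+2]) and its C3–C4 bond (6π closure) are disconnected to an aryl-substituted vinylketene and methoxyacetylene; rings B and C arrive intact.
3. The vinylketene comes from photochemical Wolff rearrangement of an (E)-α′-diazo enone, made from the methyl enone by detrifluoroacetylative diazo transfer.
4. The methyl enone comes via the Weinreb amide from an (E)-α-(arylethyl)cinnamate, assembled by Horner–Wadsworth–Emmons olefination of 2,5-bis(benzyloxy)benzaldehyde with a phosphonoacetate alkylated by 3-benzyloxyphenethyl bromide.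
5. Feature: ring A is a resorcinol monomethyl ether (C1–OMe and C3–OH meta, H on C2 and C6) with ring B on C4 (ortho to the free OH, para to OMe) and the arylethyl chain on C5. A vinylketene plus an alkoxyacetylene gives exactly this pattern, with the ketene oxygen as the free C3–OH.

Key step: step 10

Remark: the target has no stereocentre; the only stereochemical element carried through the route is the E-alkene set in step 5, which is consumed when ring A aromatises.

## Route

Step 1
Reactants: 1 2,5-dihydroxybenzaldehyde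
Product: 2 2,5-bis(benzyloxy)benzaldehyde
Conditions: BnBr (2.4 equiv), K2CO3, DMF, 60 °C
Reagents that add atoms: benzyl bromide, BrCc1ccccc1
Why: Williamson ether synthesis; both phenoxides formed by K2CO3 are benzylated while the aldehyde is untouched.

Step 2
Reactants: 3 2-(3-hydroxyphenyl)ethanol
Product: 4 2-[3-(benzyloxy)phenyl]ethanol
Conditions: BnBr (1.05 equiv), K2CO3, acetone, reflux
Reagents that add atoms: benzyl bromide, BrCc1ccccc1
Why: Williamson etherification chemoselective for the phenol, the only hydroxyl that K2CO3 deprotonates.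

Step 3
Reactants: 4 2-[3-(benzyloxy)phenyl]ethanol
Product: 5 1-(benzyloxy)-3-(2-bromoethyl)benzene
Conditions: CBr4, PPh3, CH2Cl2, 0 °C to rt
Reagents that add atoms: carbon tetrabromide, BrC(Br)(Br)Br
Why: Appel reaction; the primary alcohol is activated as an alkoxyphosphonium ion and displaced by bromide under neutral conditions that spare the benzyl ether.

Step 4
Reactants: 5 1-(benzyloxy)-3-(2-bromoethyl)benzene; 6 triethyl phosphonoacetate
Product: 7 ethyl 4-[3-(benzyloxy)phenyl]-2-(diethoxyphosphoryl)butanoate (racemic)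
Conditions: 6 (1.5 equiv), NaH, DMF, 0 °C; then 5, NaI (cat.), 60 °C
Reagents that add atoms: none
Why: SN2 C-alkylation of the sodium salt of the phosphonoacetate (a malonate-type stabilised carbanion) by the primary bromide; excess 6 limits dialkylation and the weakly basic anion limits E2 loss of HBr.

Step 5
Reactants: 7 ethyl 4-[3-(benzyloxy)phenyl]-2-(diethoxyphosphoryl)butanoate; 2 2,5-bis(benzyloxy)benzaldehyde
Product: 8 ethyl (E)-2-{[2,5-bis(benzyloxy)phenyl]methylidene}-4-[3-(benzyloxy)phenyl]butanoate
Conditions: NaH, THF, 0 °C to reflux; chromatography to remove the minor Z-isomer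
Reagents that add atoms: none
Why: Horner–Wadsworth–Emmons olefination; reversible addition of the stabilised phosphonate anion should favour the E-alkene with ring B trans to the ester.

Step 6
Reactants: 8 ethyl (E)-2-{[2,5-bis(benzyloxy)phenyl]methylidene}-4-[3-(benzyloxy)phenyl]butanoate
Product: 9 (E)-2-{[2,5-bis(benzyloxy)phenyl]methylidene}-4-[3-(benzyloxy)phenyl]-N-methoxy-N-methylbutanamide
Conditions: MeNH(OMe)·HCl, i-PrMgCl, THF, −20 to 0 °C
Reagents that add atoms: N,O-dimethylhydroxylamine hydrochloride, CNOC.Cl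
Why: Weinreb amide synthesis by direct aminolysis of the ester with the chloromagnesium amide, which forms from the amine salt faster than the Grignard reagent adds to the hindered conjugated ester.

Step 7
Reactants: 9 (E)-2-{[2,5-bis(benzyloxy)phenyl]methylidene}-4-[3-(benzyloxy)phenyl]-N-methoxy-N-methylbutanamide
Product: 10 (E)-3-{[2,5-bis(benzyloxy)phenyl]methylidene}-5-[3-(benzyloxy)phenyl]pentan-2-one
Conditions: MeMgBr, THF, 0 °C; then 1 M HCl
Reagents that add atoms: methylmagnesium bromide, C[Mg]Br
Why: Weinreb ketone synthesis; the chelated tetrahedral magnesium adduct persists until the acidic quench, so only one methyl group adds and the trisubstituted alkene is left alone.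

Step 8
Reactants: 10 (E)-3-{[2,5-bis(benzyloxy)phenyl]methylidene}-5-[3-(benzyloxy)phenyl]pentan-2-one
Product: 12 (E)-1-diazo-3-{[2,5-bis(benzyloxy)phenyl]methylidene}-5-[3-(benzyloxy)phenyl]pentan-2-one, via trifluoroacetyl diketone 11 (not isolated)
Conditions: LiN(SiMe3)2, THF, −78 °C; CF3CO2CH2CF3, −78 °C; aq. HCl work-up; then MsN3, Et3N, H2O (1 equiv), MeCN, rt
Reagents that add atoms: methanesulfonyl azide, CS(=O)(=O)N=[N+]=[N-]; 2,2,2-trifluoroethyl trifluoroacetate, O=C(OCC(F)(F)F)C(F)(F)F (its CF3CO group is carried only by intermediate 11)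
Why: Detrifluoroacetylative diazo transfer (Claisen trifluoroacetylation of the methyl enolate, the only enolisable position, then Regitz-type diazo transfer with loss of the trifluoroacetyl group onto the sulfonamide), which avoids dipolar addition of diazomethane to an unsaturated acid chloride.

Step 9
Reactants: 13 chloroacetaldehyde dimethyl acetal
Product: 15 methoxyacetylene, via sodium methoxyacetylide 14 (not isolated)
Conditions: NaNH2 (3 equiv), liq. NH3, −33 °C; evaporate NH3; cold sat. aq. NaCl, −70 °C; distil into a −78 °C trap, use at once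
Reagents that add atoms: none
Why: Double dehydroelimination (loss of MeOH, then HCl) with NaNH2 gives the alkynyl ether, held as its sodium acetylide until the aqueous quench; this is the standard preparation of 1-alkoxyalkynes from chloroacetaldehyde acetals.

Step 10
Reactants: 12 (E)-1-diazo-3-{[2,5-bis(benzyloxy)phenyl]methylidene}-5-[3-(benzyloxy)phenyl]pentan-2-one; 15 methoxyacetylene
Product: 20 2-[2,5-bis(benzyloxy)phenyl]-3-{2-[3-(benzyloxy)phenyl]ethyl}-5-methoxyphenol, via vinylketene 16 (not isolated), via 4-alkenylcyclobutenone 17 (not isolated), via dienylketene 18 (not isolated), via cyclohexadienone 19 (not isolated)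
Conditions: 15 (3 equiv), ClCH2CH2Cl, hν (300 nm lamps, Vycor tube, sealed), rt; then evaporate excess 15, toluene, 80 °C
Reagents that add atoms: none
Why: Irradiation expels N2 from 12 and the alkenyl group migrates to the carbene carbon (Wolff rearrangement) to give vinylketene 16, whose ketene C=C adds the ynol ether 15 in a [2+2] cycloaddition that forms C2–C3 and C1–C6 and gives 4-alkenylcyclobutenone 17. Under light or on warming, 17 opens by a 4π electrocyclic reaction to dienylketene 18, and ring A closes by a 6π electrocyclisation that joins the ketene carbon C3 to the styryl carbon C4; tautomerisation of cyclohexadienone 19 then gives phenol 20 irreversibly. The closest known reaction type is the Danheiser benzannulation of photochemically generated vinylketenes with alkoxy- and siloxyalkynes. No stereocentre is set, since the sp3 centres of 17 and 19 are transient and vanish on aromatisation. The selectivity needed is the regiochemistry of the [2+2] step: the polarisation of 15 by its oxygen makes the unsubstituted alkyne carbon the nucleophile toward the electrophilic ketene carbonyl carbon, which places OMe meta to the new hydroxyl and para to ring B. The E-geometry of 12 keeps ring B on the outside of the closing triene, and the ketene oxygen emerges as the free C3 hydroxyl while the alkyne oxygen is already the C1 methyl ether, so the two oxygens need no differentiation.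

Step 11
Reactants: 20 2-[2,5-bis(benzyloxy)phenyl]-3-{2-[3-(benzyloxy)phenyl]ethyl}-5-methoxyphenol
Product: 21 2-(2,5-dihydroxyphenyl)-3-[2-(3-hydroxyphenyl)ethyl]-5-methoxyphenol (target)
Conditions: H2 (1 atm), Pd/C (10 wt % Pd), EtOAc–MeOH, rt; work-up under argon
Reagents that add atoms: none
Why: Catalytic hydrogenolysis of the three benzylic C–O bonds; the aryl methyl ether, the biaryl bond and the bibenzyl chain are inert, and exclusion of air protects the hydroquinone of ring B.

## Compound list

1 | 2,5-dihydroxybenzaldehyde | O=Cc1cc(O)ccc1O | starting material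
2 | 2,5-bis(benzyloxy)benzaldehyde | O=Cc1cc(OCc2ccccc2)ccc1OCc1ccccc1 | intermediate
3 | 2-(3-hydroxyphenyl)ethanol | OCCc1cccc(O)c1 | starting material
4 | 2-[3-(benzyloxy)phenyl]ethanol | OCCc1cccc(OCc2ccccc2)c1 | intermediate
5 | 1-(benzyloxy)-3-(2-bromoethyl)benzene | BrCCc1cccc(OCc2ccccc2)c1 | intermediate
6 | triethyl phosphonoacetate | CCOC(=O)CP(=O)(OCC)OCC | starting material
7 | ethyl 4-[3-(benzyloxy)phenyl]-2-(diethoxyphosphoryl)butanoate (racemic) | CCOC(=O)C(CCc1cccc(OCc2ccccc2)c1)P(=O)(OCC)OCC | intermediate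
8 | ethyl (E)-2-{[2,5-bis(benzyloxy)phenyl]methylidene}-4-[3-(benzyloxy)phenyl]butanoate | CCOC(=O)/C(CCc1cccc(OCc2ccccc2)c1)=C/c1cc(OCc2ccccc2)ccc1OCc1ccccc1 | intermediate
9 | (E)-2-{[2,5-bis(benzyloxy)phenyl]methylidene}-4-[3-(benzyloxy)phenyl]-N-methoxy-N-methylbutanamide | CON(C)C(=O)/C(CCc1cccc(OCc2ccccc2)c1)=C/c1cc(OCc2ccccc2)ccc1OCc1ccccc1 | intermediate
10 | (E)-3-{[2,5-bis(benzyloxy)phenyl]methylidene}-5-[3-(benzyloxy)phenyl]pentan-2-one | CC(=O)/C(CCc1cccc(OCc2ccccc2)c1)=C/c1cc(OCc2ccccc2)ccc1OCc1ccccc1 | intermediate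
11 | (E)-5-{[2,5-bis(benzyloxy)phenyl]methylidene}-7-[3-(benzyloxy)phenyl]-1,1,1-trifluoroheptane-2,4-dione (not isolated) | O=C(CC(=O)C(F)(F)F)/C(CCc1cccc(OCc2ccccc2)c1)=C/c1cc(OCc2ccccc2)ccc1OCc1ccccc1 | intermediate
12 | (E)-1-diazo-3-{[2,5-bis(benzyloxy)phenyl]methylidene}-5-[3-(benzyloxy)phenyl]pentan-2-one | [N-]=[N+]=CC(=O)/C(CCc1cccc(OCc2ccccc2)c1)=C/c1cc(OCc2ccccc2)ccc1OCc1ccccc1 | intermediate
13 | chloroacetaldehyde dimethyl acetal | COC(CCl)OC | starting material
14 | sodium methoxyacetylide (not isolated) | [Na+].[C-]#COC | intermediate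
15 | methoxyacetylene | C#COC | intermediate
16 | (E)-4-[2,5-bis(benzyloxy)phenyl]-3-{2-[3-(benzyloxy)phenyl]ethyl}buta-1,3-dien-1-one (vinylketene, not isolated) | O=C=C/C(CCc1cccc(OCc2ccccc2)c1)=C/c1cc(OCc2ccccc2)ccc1OCc1ccccc1 | intermediate
17 | 4-{(E)-1-[2,5-bis(benzyloxy)phenyl]-4-[3-(benzyloxy)phenyl]but-1-en-2-yl}-3-methoxycyclobut-2-en-1-one (racemic, not isolated) | COC1=CC(=O)C1/C(CCc1cccc(OCc2ccccc2)c1)=C/c1cc(OCc2ccccc2)ccc1OCc1ccccc1 | intermediate
18 | (3E,5E)-6-[2,5-bis(benzyloxy)phenyl]-5-{2-[3-(benzyloxy)phenyl]ethyl}-3-methoxyhexa-1,3,5-trien-1-one (dienylketene, not isolated) | O=C=C/C(OC)=C\C(CCc1cccc(OCc2ccccc2)c1)=C\c1cc(OCc2ccccc2)ccc1OCc1ccccc1 | intermediate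
19 | 6-[2,5-bis(benzyloxy)phenyl]-5-{2-[3-(benzyloxy)phenyl]ethyl}-3-methoxycyclohexa-2,4-dien-1-one (racemic, not isolated) | COC1=CC(=O)C(c2cc(OCc3ccccc3)ccc2OCc2ccccc2)C(CCc2cccc(OCc3ccccc3)c2)=C1 | intermediate
20 | 2-[2,5-bis(benzyloxy)phenyl]-3-{2-[3-(benzyloxy)phenyl]ethyl}-5-methoxyphenol | COc1cc(O)c(-c2cc(OCc3ccccc3)ccc2OCc2ccccc2)c(CCc2cccc(OCc3ccccc3)c2)c1 | intermediate
21 | 2-(2,5-dihydroxyphenyl)-3-[2-(3-hydroxyphenyl)ethyl]-5-methoxyphenol | COc1cc(O)c(-c2cc(O)ccc2O)c(CCc2cccc(O)c2)c1 | target

## Step count and risks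

Total step count: 11. Longest linear sequence: 9 steps (steps 2, 3, 4, 5, 6, 7, 8, 10, 11, from compound 3).

Steps most likely to fail:

1. Step 10. E/Z photoisomerisation and photodegradation of the aryl-conjugated diazo enone may compete with Wolff rearrangement. The volatile ynol ether may be lost or polymerise during irradiation, and the phenol formed may be acylated by unreacted ketene. The fallback generates the same vinylketene in the dark; it sets out from diazoketone 12 and returns at phenol 20. Wolff rearrangement of 12 promoted by PhCO2Ag and Et3N in THF–H2O should give the homologous acid (E)-4-[2,5-bis(benzyloxy)phenyl]-3-{2-[3-(benzyloxy)phenyl]ethyl}but-3-enoic acid F1. Treatment with (COCl)2 and catalytic DMF in CH2Cl2 should give (E)-4-[2,5-bis(benzyloxy)phenyl]-3-{2-[3-(benzyloxy)phenyl]ethyl}but-3-enoyl chloride F2. Slow addition of F2 to Et3N and an excess of 15 in toluene at 60–80 °C should form 16 by dehydrochlorination, and the thermal sequence through 17, 18 and 19 should then give 20.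

2. Step 4. E2 elimination of the phenethyl bromide to the styrene and double alkylation of the phosphonoacetate may erode the alkylation. The fallback builds the same trisubstituted alkene by cross-coupling; it sets out from bromide 5 and aldehyde 2 and returns at ester 8, bypassing 7. KOt-Bu in THF turns the elimination into the intended reaction and should give 1-(benzyloxy)-3-ethenylbenzene F3. Hydroboration with 9-BBN-H in THF should give the terminal borane 9-{2-[3-(benzyloxy)phenyl]ethyl}-9-borabicyclo[3.3.1]nonane F4. Separately, Wittig reaction of 2 with Ph3P=C(Br)CO2Et in CH2Cl2 should give ethyl (Z)-2-bromo-3-[2,5-bis(benzyloxy)phenyl]prop-2-enoate F5. B-alkyl Suzuki–Miyaura coupling of F4 with F5 (PdCl2(dppf), Cs2CO3, DMF–THF–H2O, rt to 50 °C) proceeds with retention at the alkenyl bromide and should give 8 with the required E-geometry.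

3. Step 8. Trifluoroacetylation of the lithium enolate may be incomplete, or the enolate may self-condense, which would leave unactivated ketone that does not accept the diazo group. The fallback acylates diazomethane instead; it sets out from ester 8 and returns at diazoketone 12. Saponification with LiOH in THF–MeOH–H2O should give (E)-2-{[2,5-bis(benzyloxy)phenyl]methylidene}-4-[3-(benzyloxy)phenyl]butanoic acid F6. Treatment with (COCl)2 and catalytic DMF should give (E)-2-{[2,5-bis(benzyloxy)phenyl]methylidene}-4-[3-(benzyloxy)phenyl]butanoyl chloride F7. Addition of F7 to excess CH2N2 in Et2O at 0 °C should give 12; the trisubstituted, aryl-bearing alkene is expected to be a poor dipolarophile, so pyrazoline formation should stay minor.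

## Further compounds

F1 | step 10 | (E)-4-[2,5-bis(benzyloxy)phenyl]-3-{2-[3-(benzyloxy)phenyl]ethyl}but-3-enoic acid | OC(=O)C/C(CCc1cccc(OCc2ccccc2)c1)=C/c1cc(OCc2ccccc2)ccc1OCc1ccccc1
F2 | step 10 | (E)-4-[2,5-bis(benzyloxy)phenyl]-3-{2-[3-(benzyloxy)phenyl]ethyl}but-3-enoyl chloride | ClC(=O)C/C(CCc1cccc(OCc2ccccc2)c1)=C/c1cc(OCc2ccccc2)ccc1OCc1ccccc1
F3 | step 4 | 1-(benzyloxy)-3-ethenylbenzene | C=Cc1cccc(OCc2ccccc2)c1
F4 | step 4 | 9-{2-[3-(benzyloxy)phenyl]ethyl}-9-borabicyclo[3.3.1]nonane | c1ccccc1COc1cccc(CCB2C3CCCC2CCC3)c1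
F5 | step 4 | ethyl (Z)-2-bromo-3-[2,5-bis(benzyloxy)phenyl]prop-2-enoate | CCOC(=O)/C(Br)=C/c1cc(OCc2ccccc2)ccc1OCc1ccccc1
F6 | step 8 | (E)-2-{[2,5-bis(benzyloxy)phenyl]methylidene}-4-[3-(benzyloxy)phenyl]butanoic acid | OC(=O)/C(CCc1cccc(OCc2ccccc2)c1)=C/c1cc(OCc2ccccc2)ccc1OCc1ccccc1
F7 | step 8 | (E)-2-{[2,5-bis(benzyloxy)phenyl]methylidene}-4-[3-(benzyloxy)phenyl]butanoyl chloride | ClC(=O)/C(CCc1cccc(OCc2ccccc2)c1)=C/c1cc(OCc2ccccc2)ccc1OCc1ccccc1
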